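**Strategy.** Both halves of the target are the same 5,6,8-trioxygenated 2-ethyl-3-hydroxy-1,4-naphthoquinone, so the (S)-configured C2–O ether is made last, by enantioselective dehydrodimerisation of one monomer. Everything rests on a [3+3] annulation that builds the carbocyclic C1–C2–C3–C4–C4a–C8a ring. An arylmagnesium ortho to a methyl ester (C4a nucleophile; C1 electrophile on the neighbouring ring carbon C8a) opens a 5-propylidene-1,3-dioxolan-4-one at its lactone carbonyl (C4–C4a bond). Acetone is lost, and the unmasked 1,2-diketone enolate closes through C2 onto the ester (C1–C2 bond). The step exploits the ortho relationship of acyl carbons C1 and C4 on C8a/C4a and the enolisable C2–C3(=O)–C4(=O) unit.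

Key step: step 3

Remark on the chemistry: atom numbers C1–C8a are those of the naphthalene-1,3,4(2H)-trione half of the target and apply to the same carbons of the monomer. Racemic 2-hydroxypentanoic acid, methyl 2,4,5-trimethoxybenzoate and both enantiomers of 2-iodo-1,3-bis[1-(mesitylcarbamoyl)ethoxy]benzene are assumed to be purchasable.

**Step 1**
Reactants: 1 2-hydroxypentanoic acid (racemic)
Product: 2 2,2-dimethyl-5-propyl-1,3-dioxolan-4-one (racemic)
Conditions: Me2C(OMe)2, acetone, TsOH·H2O (cat.), 25 °C
Reagents that add atoms: 2,2-dimethoxypropane, COC(C)(C)OC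
Why: Acid-catalysed transacetalisation of the α-hydroxy acid (acetonide formation) should give the 1,3-dioxolan-4-one; the stereocentre is racemic and is erased in step 2.

**Step 2**
Reactants: 2 2,2-dimethyl-5-propyl-1,3-dioxolan-4-one
Product: 4 (Z)-2,2-dimethyl-5-propylidene-1,3-dioxolan-4-one, via bromide 3 (not isolated)
Conditions: NBS, AIBN (cat.), PhCF3, 85 °C; then Et3N, 0 °C to 25 °C
Reagents that add atoms: none
Why: Wohl–Ziegler radical bromination should occur at the captodative C5–H (between ring oxygen and lactone carbonyl), and E2 dehydrobromination can only give the exocyclic alkene, the (Z)-isomer being expected to predominate (the geometry has no consequence later).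

**Step 3**
Reactants: 5 methyl 2,4,5-trimethoxybenzoate; 4 (Z)-2,2-dimethyl-5-propylidene-1,3-dioxolan-4-one
Product: 8 2-ethyl-3-hydroxy-5,6,8-trimethoxynaphthalene-1,4-dione, via arylmagnesium chloride 6 (not isolated), via diketone enolate 7 (not isolated)
Conditions: TMPMgCl·LiCl (1.2 equiv), THF, 0 °C to 25 °C; then 4 (1.2 equiv), −78 °C to 25 °C, then 45 °C; 1 M HCl
Reagents that add atoms: none
Why: Proposed new method: the ester and the flanking methoxy group direct magnesiation to the one C–H between them to give 6, which adds to the lactone carbonyl of 4; collapse of the tetrahedral adduct releases a hemiketal alkoxide that sheds acetone and so unmasks, regiospecifically, the magnesium enolate 7 of an aryl 1,2-diketone (C4–C4a bond). The enolate carbon C2 then attacks the neighbouring methyl ester in a Dieckmann condensation (C1–C2 bond), and loss of methoxide followed by deprotonation of the acidic trione to the hydroxyquinone salt makes the sequence irreversible. The closest known reaction types are acyl transfer from 5-ylidene-1,3-dioxolan-4-ones (masked enols of 2-oxo acids) to nucleophiles and the alkoxide-induced opening and Dieckmann reclosure of 3-alkylidene-isochromane-1,4-diones to 3-alkyl-2-hydroxy-1,4-naphthoquinones. The carbocyclic ring closes in a 6-(enolexo)-exo-trig mode; no stereocentre is formed and the alkene geometry of 4 is lost in 7. The step needs site-selective metalation (the other ring C–H lies between two methoxy groups and has no ester beside it), 1,2- instead of 1,4-addition to 4 (its β-carbon is deactivated by the enol-ether oxygen) and single acylation (at −78 °C the tetrahedral adduct should persist until 6 is consumed, and the anionic charge of 7 shields the new ketone). C- over O-acylation in the closure is secured by the six- against seven-membered ring.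

**Step 4**
Reactants: 8 2-ethyl-3-hydroxy-5,6,8-trimethoxynaphthalene-1,4-dione (two molecules)
Product: 9 (2S)-2-ethyl-2-[(3-ethyl-5,7,8-trimethoxy-1,4-dioxo-1,4-dihydronaphthalen-2-yl)oxy]-5,6,8-trimethoxynaphthalene-1,3,4(2H)-trione
Conditions: C2-symmetric 2-iodo-1,3-bis[1-(mesitylcarbamoyl)ethoxy]benzene (0.55 equiv, enantiomer chosen to give the (2S) product), mCPBA (0.55 equiv), CF3CO2H (1.1 equiv), CH2Cl2, 25 °C; then 8, 4 Å MS, CH2Cl2–(CF3)2CHOH, −40 °C
Reagents that add atoms: none
Why: Proposed new method: the acidic enol OH of 8 should exchange onto the trivalent iodine of the aryl-λ3-iodane made in the flask, a second molecule of 8 should enter as the other oxygen ligand, and ligand coupling (attack of that oxygen on enol carbon C2 with reductive loss of the iodoarene) should form the quaternary C2–O bond; the hydrogen-bonded lactamide arms of the reagent are expected to shield one enantiotopic face of the planar enol, so the (S)-centre is set under reagent control (the sense of induction is to be established on the first run), O- over C-attack follows from the fully substituted nucleophilic carbon, and the reaction stops at the dimer because 9 has no enol left; the closest known reaction types are the dehydrodimerisation of 3-alkyl-2-hydroxy-1,4-naphthoquinones by one-electron oxidants to the same C–O-linked triones and the enantioselective oxygenative dearomatisation of naphthols and 2-alkylphenols by chiral aryl-λ3-iodanes.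

**Step 5**
Reactants: 9 (2S)-hexamethyl ether
Product: 10 (2S)-2-ethyl-2-[(3-ethyl-5,7,8-trihydroxy-1,4-dioxo-1,4-dihydronaphthalen-2-yl)oxy]-5,6,8-trihydroxynaphthalene-1,3,4(2H)-trione (CNP0325426.1)
Conditions: BBr3 (12 equiv), CH2Cl2, −78 °C to 0 °C; H2O
Reagents that add atoms: none
Why: Lewis-acid ether cleavage (BBr3 demethylation) should remove all six methyl groups by bromide attack at methyl, helped by chelation to the peri carbonyls, while the bridging ether offers no carbon open to SN2 attack and the quaternary (S)-centre has no pathway for epimerisation.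

**Compound list**
1 | 2-hydroxypentanoic acid (racemic) | CCCC(O)C(=O)O | starting material
2 | 2,2-dimethyl-5-propyl-1,3-dioxolan-4-one (racemic) | CCCC1OC(C)(C)OC1=O | intermediate
3 | 5-bromo-2,2-dimethyl-5-propyl-1,3-dioxolan-4-one (racemic, not isolated) | CCCC1(Br)OC(C)(C)OC1=O | intermediate
4 | (Z)-2,2-dimethyl-5-propylidene-1,3-dioxolan-4-one | CC/C=C1\OC(C)(C)OC1=O | intermediate
5 | methyl 2,4,5-trimethoxybenzoate | COC(=O)c1cc(OC)c(OC)cc1OC | starting material
6 | [2,3,5-trimethoxy-6-(methoxycarbonyl)phenyl]magnesium chloride (not isolated) | COC(=O)c1c([Mg]Cl)c(OC)c(OC)cc1OC | intermediate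
7 | chloromagnesium enolate (towards C2) of methyl 3,4,6-trimethoxy-2-(2-oxopentanoyl)benzoate (not isolated) | CCC=C(O[Mg]Cl)C(=O)c1c(OC)c(OC)cc(OC)c1C(=O)OC | intermediate
8 | 2-ethyl-3-hydroxy-5,6,8-trimethoxynaphthalene-1,4-dione | CCC1=C(O)C(=O)c2c(OC)c(OC)cc(OC)c2C1=O | intermediate
9 | (2S)-2-ethyl-2-[(3-ethyl-5,7,8-trimethoxy-1,4-dioxo-1,4-dihydronaphthalen-2-yl)oxy]-5,6,8-trimethoxynaphthalene-1,3,4(2H)-trione | CCC1=C(O[C@]2(CC)C(=O)C(=O)c3c(OC)c(OC)cc(OC)c3C2=O)C(=O)c2c(OC)c(OC)cc(OC)c2C1=O | intermediate
10 | (2S)-2-ethyl-2-[(3-ethyl-5,7,8-trihydroxy-1,4-dioxo-1,4-dihydronaphthalen-2-yl)oxy]-5,6,8-trihydroxynaphthalene-1,3,4(2H)-trione | CCC1=C(O[C@]2(CC)C(=O)C(=O)c3c(O)c(O)cc(O)c3C2=O)C(=O)c2c(O)c(O)cc(O)c2C1=O | target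

**Totals.** Total step count: 5. Longest linear sequence: 5 steps (1 → 2 → 4 → 8 → 9 → 10).

**Steps most likely to fail**

Step 3 (Proposed new method). The one-flask sequence may be diverted in three ways: capture of the arylmagnesium by the liberated acetone, lactonisation of the tetrahedral alkoxide onto the neighbouring ester, or arrest before the Dieckmann closure. The fallback is stepwise and uses known chemistry. Setting out from 5, the same magnesiation followed by an iodine quench should give methyl 2-iodo-3,4,6-trimethoxybenzoate F1. Sonogashira coupling with pent-1-yne (Pd(PPh3)2Cl2, CuI, Et3N) should give methyl 3,4,6-trimethoxy-2-(pent-1-yn-1-yl)benzoate F2. Oxidation of the alkyne with buffered KMnO4 (NaHCO3, MgSO4, aqueous acetone) should give methyl 3,4,6-trimethoxy-2-(2-oxopentanoyl)benzoate F3. NaOMe in MeOH should then close the ring by Dieckmann condensation, and the route is rejoined at 8.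

Step 4 (Proposed new method). Facial selectivity may be poor, or the iodane-bound enol may be intercepted by trifluoroacetate or 3-chlorobenzoate instead of the second quinone. The fallback uses known chemistry. Setting out from 8, oxidation with PbO2 in acetic acid, the established one-electron dehydrodimerisation of 3-alkyl-2-hydroxy-1,4-naphthoquinones, should give the racemic hexamethyl ether F4. This is resolved by preparative chromatography on an amylose tris(3,5-dimethylphenylcarbamate) stationary phase. The (R)-enantiomer F5 is set aside, and the (S)-enantiomer is 9, where the route is rejoined.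

Step 5. The bridging ether may be lost through bromide addition–elimination at the quinone carbon, or the two non-peri methoxy groups may be cleaved incompletely. The fallback replaces methyl by benzyl ethers, which leave under non-nucleophilic conditions. Setting out from 5, BBr3 at −78 °C to 0 °C should give methyl 2,4,5-trihydroxybenzoate F6, and BnBr with K2CO3 in DMF should give methyl 2,4,5-tris(benzyloxy)benzoate F7. The conditions of step 3 (with 4) should then give 5,6,8-tris(benzyloxy)-2-ethyl-3-hydroxynaphthalene-1,4-dione F8. The conditions of step 4 should give (2S)-5,6,8-tris(benzyloxy)-2-{[5,7,8-tris(benzyloxy)-3-ethyl-1,4-dioxo-1,4-dihydronaphthalen-2-yl]oxy}-2-ethylnaphthalene-1,3,4(2H)-trione F9. BCl3 with pentamethylbenzene in CH2Cl2 at −78 °C should remove all six benzyl groups, and the route is rejoined at 10.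

**Further compounds**
F1 | step 3 | methyl 2-iodo-3,4,6-trimethoxybenzoate | COC(=O)c1c(I)c(OC)c(OC)cc1OC
F2 | step 3 | methyl 3,4,6-trimethoxy-2-(pent-1-yn-1-yl)benzoate | CCCC#Cc1c(OC)c(OC)cc(OC)c1C(=O)OC
F3 | step 3 | methyl 3,4,6-trimethoxy-2-(2-oxopentanoyl)benzoate | CCCC(=O)C(=O)c1c(OC)c(OC)cc(OC)c1C(=O)OC
F4 | step 4 | racemic 2-ethyl-2-[(3-ethyl-5,7,8-trimethoxy-1,4-dioxo-1,4-dihydronaphthalen-2-yl)oxy]-5,6,8-trimethoxynaphthalene-1,3,4(2H)-trione | CCC1=C(OC2(CC)C(=O)C(=O)c3c(OC)c(OC)cc(OC)c3C2=O)C(=O)c2c(OC)c(OC)cc(OC)c2C1=O
F5 | step 4 | (2R)-2-ethyl-2-[(3-ethyl-5,7,8-trimethoxy-1,4-dioxo-1,4-dihydronaphthalen-2-yl)oxy]-5,6,8-trimethoxynaphthalene-1,3,4(2H)-trione | CCC1=C(O[C@@]2(CC)C(=O)C(=O)c3c(OC)c(OC)cc(OC)c3C2=O)C(=O)c2c(OC)c(OC)cc(OC)c2C1=O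
F6 | step 5 | methyl 2,4,5-trihydroxybenzoate | COC(=O)c1cc(O)c(O)cc1O
F7 | step 5 | methyl 2,4,5-tris(benzyloxy)benzoate | COC(=O)c1cc(OCc2ccccc2)c(OCc2ccccc2)cc1OCc1ccccc1
F8 | step 5 | 5,6,8-tris(benzyloxy)-2-ethyl-3-hydroxynaphthalene-1,4-dione | CCC1=C(O)C(=O)c2c(OCc3ccccc3)c(OCc3ccccc3)cc(OCc3ccccc3)c2C1=O
F9 | step 5 | (2S)-5,6,8-tris(benzyloxy)-2-{[5,7,8-tris(benzyloxy)-3-ethyl-1,4-dioxo-1,4-dihydronaphthalen-2-yl]oxy}-2-ethylnaphthalene-1,3,4(2H)-trione | CCC1=C(O[C@]2(CC)C(=O)C(=O)c3c(OCc4ccccc4)c(OCc4ccccc4)cc(OCc4ccccc4)c3C2=O)C(=O)c2c(OCc3ccccc3)c(OCc3ccccc3)cc(OCc3ccccc3)c2C1=O
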